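**Retrosynthetic overview**
- The strategy rests on the 5-hydroxyindole unit: its benzo ring is a para-aminophenol (N1 on C7a, OH on C5) and C3a, ortho to the nitrogen-bearing carbon, carries the C3=C2 enamine carbons, which is the imprint of 1,4-benzoquinone plus an enamine N–CH=C(Ar). The only free OH of the target is therefore a former quinone carbonyl and needs no protecting group.
- Last step: acid removes N-(2,4-dimethoxybenzyl) and N-Boc from 18. Key disconnection: the C3–C3a and N1–C7a bonds of the hydroxyindole, leading back to enamine 14 and 1,4-benzoquinone (Nenitzescu annulation).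
- 14 comes from arylacetaldehyde 11 and 2,4-dimethoxybenzylamine; 11 comes from aldehyde 9 by methoxymethylene Wittig homologation and hydrolysis.
- 9 comes from Suzuki coupling of bromoaldehyde 4 (1,2,4,5-tetramethoxybenzene: dibromination, then mono Br–Li exchange and formylation) with boronate 8 (5-methoxyindole: iodination, Boc protection, borylation).
- Ring order: the central benzene ring and the methoxyindole are bought; the only ring formed is the pyrrole ring of the hydroxyindole, whose benzo ring is the quinone.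

Key step: step 9

Assumption: the condensation product of step 8 is an imine/secondary-enamine tautomer pair; it is drawn and numbered as the carbon-nucleophilic (E)-enamine 14 and is used crude. The target has no stereocentre, and both aryl–indolyl axes sit on a ring with identical ortho groups, so no stereoisomers arise.

**Step 1**
Reactants: 1 1,2,4,5-tetramethoxybenzene
Product: 2 1,4-dibromo-2,3,5,6-tetramethoxybenzene
Conditions: Br2 (2.2 equiv), CH2Cl2, 0 °C to rt
Reagents that add atoms: bromine, BrBr
Why: Electrophilic aromatic bromination; the two open ring positions of 1 are each flanked by two methoxy groups and are the only sites available, so dibromination is unambiguous.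

**Step 2**
Reactants: 2 1,4-dibromo-2,3,5,6-tetramethoxybenzene
Product: 4 4-bromo-2,3,5,6-tetramethoxybenzaldehyde, via aryllithium 3 (not isolated)
Conditions: n-BuLi (1.0 equiv), THF, −78 °C; DMF, −78 to 0 °C; 1 M HCl work-up
Reagents that add atoms: N,N-dimethylformamide, CN(C)C=O
Why: Bromine–lithium exchange with one equivalent of n-BuLi should stop at the monolithio stage, and formylation of the ortho-methoxy-stabilized aryllithium with DMF desymmetrizes the ring without statistics.

**Step 3**
Reactants: 5 5-methoxyindole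
Product: 7 tert-butyl 3-iodo-5-methoxyindole-1-carboxylate, via 3-iodo-5-methoxy-1H-indole 6 (not isolated)
Conditions: I2 (1.05 equiv), KOH, DMF, rt; then Boc2O, DMAP (cat.), rt
Reagents that add atoms: iodine, II; di-tert-butyl dicarbonate, CC(C)(C)OC(=O)OC(=O)OC(C)(C)C
Why: Electrophilic iodination at indole C3, the most nucleophilic carbon, followed in the same flask by DMAP-catalysed N-acylation, which stabilizes the labile 3-iodoindole.

**Step 4**
Reactants: 7 tert-butyl 3-iodo-5-methoxyindole-1-carboxylate
Product: 8 tert-butyl 5-methoxy-3-(4,4,5,5-tetramethyl-1,3,2-dioxaborolan-2-yl)indole-1-carboxylate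
Conditions: B2pin2, PdCl2(dppf) (cat.), KOAc, 1,4-dioxane, 80 °C
Reagents that add atoms: bis(pinacolato)diboron, CC1(C)OB(OC1(C)C)B1OC(C)(C)C(C)(C)O1
Why: Miyaura borylation; the C–I bond adds to zerovalent palladium, acetate-assisted transmetalation with the diboron follows, and the weak base does not trigger homocoupling or attack the Boc group.

**Step 5**
Reactants: 4 4-bromo-2,3,5,6-tetramethoxybenzaldehyde; 8 tert-butyl 5-methoxy-3-(4,4,5,5-tetramethyl-1,3,2-dioxaborolan-2-yl)indole-1-carboxylate
Product: 9 tert-butyl 3-(4-formyl-2,3,5,6-tetramethoxyphenyl)-5-methoxyindole-1-carboxylate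
Conditions: Pd(OAc)2 (cat.), SPhos, K3PO4, toluene/H2O (10:1), 80 °C
Reagents that add atoms: none
Why: Suzuki–Miyaura coupling; the para-formyl group speeds oxidative addition of the electron-rich bromide, SPhos tolerates the two ortho methoxy groups, and the phosphate base is mild enough to keep the N-Boc group.

**Step 6**
Reactants: 9 tert-butyl 3-(4-formyl-2,3,5,6-tetramethoxyphenyl)-5-methoxyindole-1-carboxylate
Product: 10 tert-butyl 5-methoxy-3-[2,3,5,6-tetramethoxy-4-(2-methoxyvinyl)phenyl]indole-1-carboxylate (expected as an E/Z mixture, both isomers serving equally)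
Conditions: Ph3P(CH2OMe)Cl, KHMDS, THF, 0 °C; then 9, 0 °C to rt
Reagents that add atoms: (methoxymethyl)triphenylphosphonium chloride, COC[P+](c1ccccc1)(c1ccccc1)c1ccccc1.[Cl-]
Why: Wittig olefination with the methoxymethylene ylide adds the one carbon needed; the preformed ylide is not nucleophilic toward the carbamate, and the alkene geometry is irrelevant because it is lost on hydrolysis.

**Step 7**
Reactants: 10 tert-butyl 5-methoxy-3-[2,3,5,6-tetramethoxy-4-(2-methoxyvinyl)phenyl]indole-1-carboxylate
Product: 11 tert-butyl 5-methoxy-3-[2,3,5,6-tetramethoxy-4-(2-oxoethyl)phenyl]indole-1-carboxylate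
Conditions: 2 M aq. HCl, THF, rt; used promptly
Reagents that add atoms: water, O
Why: Acid-catalysed enol ether hydrolysis (protonation at the aryl-bearing carbon, water addition to the oxocarbenium ion, loss of methanol); dilute aqueous acid at room temperature should leave the N-Boc indole and the aryl methyl ethers untouched.

**Step 8**
Reactants: 11 tert-butyl 5-methoxy-3-[2,3,5,6-tetramethoxy-4-(2-oxoethyl)phenyl]indole-1-carboxylate; 12 2,4-dimethoxybenzylamine
Product: 14 tert-butyl 3-{4-[(E)-2-(2,4-dimethoxybenzylamino)vinyl]-2,3,5,6-tetramethoxyphenyl}-5-methoxyindole-1-carboxylate, via imine tautomer 13 (not isolated)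
Conditions: 12 (1.0 equiv), MgSO4, CH2Cl2, rt; filter, concentrate, use at once
Reagents that add atoms: none
Why: Imine condensation driven by a drying agent, with imine–enamine tautomerism supplying the aryl-conjugated secondary enamine; exactly one equivalent of amine is used so that no free amine remains to add to the quinone in the next step.

**Step 9**
Reactants: 14 tert-butyl 3-{4-[(E)-2-(2,4-dimethoxybenzylamino)vinyl]-2,3,5,6-tetramethoxyphenyl}-5-methoxyindole-1-carboxylate; 15 1,4-benzoquinone
Product: 18 tert-butyl 3-{4-[1-(2,4-dimethoxybenzyl)-5-hydroxyindol-3-yl]-2,3,5,6-tetramethoxyphenyl}-5-methoxyindole-1-carboxylate, via hydroquinone Michael adduct 16 (not isolated), via quinone enamine 17 (not isolated)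
Conditions: 15 (1.2 equiv), ZnCl2 (0.2 equiv), CH2Cl2, 0 °C to rt, argon; 14 added slowly to the quinone
Reagents that add atoms: none
Why: Proposed new method: the enamine carbon that carries the tetramethoxyaryl ring adds in a Michael sense to C2 of the ZnCl2-activated quinone and the adduct tautomerizes to hydroquinone 16; a second quinone molecule oxidizes 16 to quinone 17, whose N–H attacks the neighbouring quinone carbonyl, and the carbinolamine loses water to a quinone iminium ion that the hydroquinone formed reduces to the 5-hydroxyindole, so that one quinone is consumed and one water is lost overall. The closest known reaction type is the Nenitzescu synthesis of 5-hydroxyindoles from 1,4-benzoquinone and β-aminocrotonates, which has not been shown for an aldehyde-derived secondary enamine whose nucleophilic carbon carries an aryl ring in place of an ester. The pyrrole ring closes by 5-exo-trig attack of nitrogen on the carbonyl carbon (N1–C7a) after the intermolecular C3–C3a bond is made, and no stereocentre is formed. The step needs carbon attack before nitrogen attack and nitrogen closure in preference to oxygen closure: the first is inherent in the enamine, and the second should be favoured by inverse addition into excess quinone, which oxidizes 16 quickly to 17 (no phenol left to close on the iminium carbon), in an aprotic medium free of Brønsted acid. Regiochemistry is fixed because nitrogen can only close ortho to the new C–C bond, which leaves the second quinone oxygen para to nitrogen as the C5 hydroxyl. The N-Boc group keeps the methoxyindole from adding to the quinone, and the twisted, electron-rich aryl ring does not drain the nucleophilicity of the enamine.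

**Step 10**
Reactants: 18 tert-butyl 3-{4-[1-(2,4-dimethoxybenzyl)-5-hydroxyindol-3-yl]-2,3,5,6-tetramethoxyphenyl}-5-methoxyindole-1-carboxylate
Product: 19 3-[2,3,5,6-tetramethoxy-4-(5-methoxy-1H-indol-3-yl)phenyl]-1H-indol-5-ol (CNP0244913.0)
Conditions: TFA/CH2Cl2 (1:1), anisole (10 equiv), rt to 40 °C
Reagents that add atoms: none
Why: Acidolysis; the Boc group leaves as the tert-butyl cation and CO2, and the protonated N-benzylindole expels the stabilized 2,4-dimethoxybenzyl cation, which anisole traps by Friedel–Crafts alkylation, while the phenol and the aryl methyl ethers are stable to TFA.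

**Compound list**
1 | 1,2,4,5-tetramethoxybenzene | COc1cc(OC)c(OC)cc1OC | starting material
2 | 1,4-dibromo-2,3,5,6-tetramethoxybenzene | COc1c(Br)c(OC)c(OC)c(Br)c1OC | intermediate
3 | (4-bromo-2,3,5,6-tetramethoxyphenyl)lithium | [Li]c1c(OC)c(OC)c(Br)c(OC)c1OC | intermediate
4 | 4-bromo-2,3,5,6-tetramethoxybenzaldehyde | COc1c(Br)c(OC)c(OC)c(C=O)c1OC | intermediate
5 | 5-methoxyindole | COc1ccc2[nH]ccc2c1 | starting material
6 | 3-iodo-5-methoxy-1H-indole | COc1ccc2[nH]cc(I)c2c1 | intermediate
7 | tert-butyl 3-iodo-5-methoxyindole-1-carboxylate | COc1ccc2c(c1)c(I)cn2C(=O)OC(C)(C)C | intermediate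
8 | tert-butyl 5-methoxy-3-(4,4,5,5-tetramethyl-1,3,2-dioxaborolan-2-yl)indole-1-carboxylate | COc1ccc2c(c1)c(cn2C(=O)OC(C)(C)C)B1OC(C)(C)C(C)(C)O1 | intermediate
9 | tert-butyl 3-(4-formyl-2,3,5,6-tetramethoxyphenyl)-5-methoxyindole-1-carboxylate | COc1ccc2c(c1)c(cn2C(=O)OC(C)(C)C)-c1c(OC)c(OC)c(C=O)c(OC)c1OC | intermediate
10 | tert-butyl 5-methoxy-3-[2,3,5,6-tetramethoxy-4-(2-methoxyvinyl)phenyl]indole-1-carboxylate (E/Z mixture, geometry not specified) | COC=Cc1c(OC)c(OC)c(-c2cn(C(=O)OC(C)(C)C)c3ccc(OC)cc23)c(OC)c1OC | intermediate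
11 | tert-butyl 5-methoxy-3-[2,3,5,6-tetramethoxy-4-(2-oxoethyl)phenyl]indole-1-carboxylate | COc1ccc2c(c1)c(cn2C(=O)OC(C)(C)C)-c1c(OC)c(OC)c(CC=O)c(OC)c1OC | intermediate
12 | 2,4-dimethoxybenzylamine | COc1ccc(CN)c(OC)c1 | starting material
13 | tert-butyl 3-{4-[(2E)-2-(2,4-dimethoxybenzylimino)ethyl]-2,3,5,6-tetramethoxyphenyl}-5-methoxyindole-1-carboxylate | COc1ccc2c(c1)c(cn2C(=O)OC(C)(C)C)-c1c(OC)c(OC)c(C/C=N/Cc2ccc(OC)cc2OC)c(OC)c1OC | intermediate
14 | tert-butyl 3-{4-[(E)-2-(2,4-dimethoxybenzylamino)vinyl]-2,3,5,6-tetramethoxyphenyl}-5-methoxyindole-1-carboxylate | COc1ccc2c(c1)c(cn2C(=O)OC(C)(C)C)-c1c(OC)c(OC)c(/C=C/NCc2ccc(OC)cc2OC)c(OC)c1OC | intermediate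
15 | 1,4-benzoquinone | O=C1C=CC(=O)C=C1 | starting material
16 | tert-butyl 3-{4-[1-(2,5-dihydroxyphenyl)-2-(2,4-dimethoxybenzylamino)vinyl]-2,3,5,6-tetramethoxyphenyl}-5-methoxyindole-1-carboxylate (amino group cis to the dihydroxyphenyl ring) | COc1ccc2c(c1)c(cn2C(=O)OC(C)(C)C)-c1c(OC)c(OC)c(/C(c2cc(O)ccc2O)=C/NCc2ccc(OC)cc2OC)c(OC)c1OC | intermediate
17 | tert-butyl 3-{4-[2-(2,4-dimethoxybenzylamino)-1-(3,6-dioxocyclohexa-1,4-dien-1-yl)vinyl]-2,3,5,6-tetramethoxyphenyl}-5-methoxyindole-1-carboxylate (amino group cis to the quinone ring) | COc1ccc2c(c1)c(cn2C(=O)OC(C)(C)C)-c1c(OC)c(OC)c(/C(C2=CC(=O)C=CC2=O)=C/NCc2ccc(OC)cc2OC)c(OC)c1OC | intermediate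
18 | tert-butyl 3-{4-[1-(2,4-dimethoxybenzyl)-5-hydroxyindol-3-yl]-2,3,5,6-tetramethoxyphenyl}-5-methoxyindole-1-carboxylate | COc1ccc2c(c1)c(cn2C(=O)OC(C)(C)C)-c1c(OC)c(OC)c(-c2cn(Cc3ccc(OC)cc3OC)c3ccc(O)cc23)c(OC)c1OC | intermediate
19 | 3-[2,3,5,6-tetramethoxy-4-(5-methoxy-1H-indol-3-yl)phenyl]-1H-indol-5-ol (CNP0244913.0) | COc1ccc2[nH]cc(-c3c(OC)c(OC)c(-c4c[nH]c5ccc(O)cc45)c(OC)c3OC)c2c1 | target

**Step count**
Total steps: 10. Longest linear sequence: 8 steps (1 → 2 → 4 → 9 → 10 → 11 → 14 → 18 → 19; the branch from 5 is equally long).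

**Steps most likely to fail**

1. Step 9 (proposed new method). The hydroquinone hydroxyl of the Michael adduct may close on the iminium carbon and expel the amine (benzofuran formation) faster than oxidation and nitrogen closure occur. The enamine may also hydrolyse or add to the quinone through nitrogen. Fallback (known chemistry, Fischer indole synthesis), setting out from 11 and returning at 19:
   - 11 is condensed with 4-(benzyloxy)phenylhydrazine hydrochloride in acetic acid to give tert-butyl 3-[4-(2-{2-[4-(benzyloxy)phenyl]hydrazinylidene}ethyl)-2,3,5,6-tetramethoxyphenyl]-5-methoxyindole-1-carboxylate F1.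
   - Warming F1 to 60 °C in the same medium should bring about [3,3]-sigmatropic rearrangement, cyclization and loss of ammonia to give tert-butyl 3-{4-[5-(benzyloxy)-1H-indol-3-yl]-2,3,5,6-tetramethoxyphenyl}-5-methoxyindole-1-carboxylate F2. The para-substituted hydrazine can only give the 5-oxygenated indole.
   - Hydrogenolysis (H2, Pd/C, EtOAc/MeOH) then frees the phenol as tert-butyl 3-[4-(5-hydroxy-1H-indol-3-yl)-2,3,5,6-tetramethoxyphenyl]-5-methoxyindole-1-carboxylate F3.
   - TFA in CH2Cl2 removes the Boc group to give 19.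

2. Step 10. Cleavage of the N-benzyl bond may be incomplete, or the 2,4-dimethoxybenzyl cation may re-alkylate the electron-rich indole and phenol rings before anisole traps it. Fallback, setting out from 11 and returning at 19, replaces acid-labile N-protection by a base-labile group (it presupposes that step 9 works):
   - 11 is condensed with 2-(phenylsulfonyl)ethylamine (MgSO4, CH2Cl2) to give tert-butyl 5-methoxy-3-[2,3,5,6-tetramethoxy-4-((E)-2-{[2-(phenylsulfonyl)ethyl]amino}vinyl)phenyl]indole-1-carboxylate F4.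
   - Annulation of F4 with 15 under the conditions of step 9 should give tert-butyl 3-(4-{5-hydroxy-1-[2-(phenylsulfonyl)ethyl]indol-3-yl}-2,3,5,6-tetramethoxyphenyl)-5-methoxyindole-1-carboxylate F5.
   - TFA in CH2Cl2 at room temperature removes only the Boc group to give 3-[2,3,5,6-tetramethoxy-4-(5-methoxy-1H-indol-3-yl)phenyl]-1-[2-(phenylsulfonyl)ethyl]indol-5-ol F6.
   - Excess t-BuOK in DMF should then release phenyl vinyl sulfone by retro-Michael (E1cB) elimination, a known way to free pyrrole and indole nitrogen, giving 19 after neutralization.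

3. Step 5. Protodeboronation of the indol-3-ylboronate may outrun the slow transmetalation onto the doubly ortho-substituted arylpalladium bromide, and the aqueous base may partly remove the Boc group. Fallback, setting out from 7 and returning at 9, uses a tin nucleophile that cannot protodeboronate:
   - 7 is stannylated with hexabutylditin (Pd(PPh3)4, toluene, 100 °C) to give tert-butyl 5-methoxy-3-(tributylstannyl)indole-1-carboxylate F7.
   - Stille coupling of F7 with 4 (Pd(PPh3)4, CuI, CsF, DMF, 50 °C, no water) gives 9.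

**Further compounds**
F1 | step 9 | tert-butyl 3-[4-(2-{2-[4-(benzyloxy)phenyl]hydrazinylidene}ethyl)-2,3,5,6-tetramethoxyphenyl]-5-methoxyindole-1-carboxylate | COc1ccc2c(c1)c(cn2C(=O)OC(C)(C)C)-c1c(OC)c(OC)c(CC=NNc2ccc(OCc3ccccc3)cc2)c(OC)c1OC
F2 | step 9 | tert-butyl 3-{4-[5-(benzyloxy)-1H-indol-3-yl]-2,3,5,6-tetramethoxyphenyl}-5-methoxyindole-1-carboxylate | COc1ccc2c(c1)c(cn2C(=O)OC(C)(C)C)-c1c(OC)c(OC)c(-c2c[nH]c3ccc(OCc4ccccc4)cc23)c(OC)c1OC
F3 | step 9 | tert-butyl 3-[4-(5-hydroxy-1H-indol-3-yl)-2,3,5,6-tetramethoxyphenyl]-5-methoxyindole-1-carboxylate | COc1ccc2c(c1)c(cn2C(=O)OC(C)(C)C)-c1c(OC)c(OC)c(-c2c[nH]c3ccc(O)cc23)c(OC)c1OC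
F4 | step 10 | tert-butyl 5-methoxy-3-[2,3,5,6-tetramethoxy-4-((E)-2-{[2-(phenylsulfonyl)ethyl]amino}vinyl)phenyl]indole-1-carboxylate | COc1ccc2c(c1)c(cn2C(=O)OC(C)(C)C)-c1c(OC)c(OC)c(/C=C/NCCS(=O)(=O)c2ccccc2)c(OC)c1OC
F5 | step 10 | tert-butyl 3-(4-{5-hydroxy-1-[2-(phenylsulfonyl)ethyl]indol-3-yl}-2,3,5,6-tetramethoxyphenyl)-5-methoxyindole-1-carboxylate | COc1ccc2c(c1)c(cn2C(=O)OC(C)(C)C)-c1c(OC)c(OC)c(-c2cn(CCS(=O)(=O)c3ccccc3)c3ccc(O)cc23)c(OC)c1OC
F6 | step 10 | 3-[2,3,5,6-tetramethoxy-4-(5-methoxy-1H-indol-3-yl)phenyl]-1-[2-(phenylsulfonyl)ethyl]indol-5-ol | COc1ccc2[nH]cc(-c3c(OC)c(OC)c(-c4cn(CCS(=O)(=O)c5ccccc5)c5ccc(O)cc45)c(OC)c3OC)c2c1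
F7 | step 5 | tert-butyl 5-methoxy-3-(tributylstannyl)indole-1-carboxylate | CCCC[Sn](CCCC)(CCCC)c1cn(C(=O)OC(C)(C)C)c2ccc(OC)cc12
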